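The target is the C2-symmetric benzylic dimer of (S)-herbertenediol, so the plan rests on the central ArCH2–CH2Ar bond. In each benzene ring (C-1 cyclopentyl, C-2 and C-3 oxygen, C-5 benzylic carbon) the C-2 hydroxyl lies para to the benzylic carbon, and both carbons ortho to it are blocked. Hydrogen-atom abstraction from the 3-O-methyl monomer, a plain ArCH3 phenol, therefore funnels into a p-quinone methide. Two of these join at their exocyclic CH2 carbons, both rings rearomatise, and the bond arises by net double C(sp3)–H dehydrogenation without any benzylic prefunctionalisation. The monomer comes from creosol and 3-methylcyclopentenone by Pd-catalysed asymmetric conjugate arylation.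

Key step: step 9

Assumption: in step 4 the (R,R)-antipode of Ph-BOX, 2,2'-(propane-2,2-diyl)bis(4-phenyl-4,5-dihydrooxazole), is taken to deliver the (S)-ketone; both antipodes are commercial, and the other one is used if the first run shows the opposite sense.

Step 1
Reactants: 1 creosol (2-methoxy-4-methylphenol)
Product: 2 2-bromo-6-methoxy-4-methylphenol
Conditions: Br2 (1.0 equiv), CH2Cl2, −10 to 0 °C
Reagents that add atoms: bromine, BrBr
Why: Electrophilic aromatic bromination is steered by the free hydroxyl group, the strongest donor on the ring, whose para position is blocked by the methyl group, so bromine should enter the open ortho position C-6.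

Step 2
Reactants: 2 2-bromo-6-methoxy-4-methylphenol
Product: 3 2-(benzyloxy)-1-bromo-3-methoxy-5-methylbenzene
Conditions: BnBr, K2CO3, DMF, rt
Reagents that add atoms: benzyl bromide, BrCc1ccccc1
Why: Williamson ether synthesis on the phenoxide masks the acidic OH for the organometallic and enolate steps with a group that the later hydrogenation removes at no extra cost.

Step 3
Reactants: 3 2-(benzyloxy)-1-bromo-3-methoxy-5-methylbenzene
Product: 6 [2-(benzyloxy)-3-methoxy-5-methylphenyl]boronic acid, via aryllithium 4 (not isolated), via lithium aryltriisopropoxyborate 5 (not isolated)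
Conditions: n-BuLi, THF, −78 °C; B(Oi-Pr)3, −78 °C to rt; 1 M HCl
Reagents that add atoms: triisopropyl borate, CC(C)OB(OC(C)C)OC(C)C; water, O
Why: Bromine–lithium exchange followed by borylation works because the exchange at −78 °C is far faster than benzylic deprotonation or Wittig rearrangement of the benzyl ether, and the borate traps the aryllithium as an ate complex that acid hydrolyses to the boronic acid.

Step 4
Reactants: 6 [2-(benzyloxy)-3-methoxy-5-methylphenyl]boronic acid; 7 3-methylcyclopent-2-en-1-one
Product: 8 (3S)-3-[2-(benzyloxy)-3-methoxy-5-methylphenyl]-3-methylcyclopentan-1-one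
Conditions: PdCl2[(R,R)-Ph-BOX] (5 mol %), AgSbF6 (12 mol %), 6 (2 equiv), MeOH/H2O, 40 °C
Reagents that add atoms: none
Why: Pd(II)-catalysed asymmetric conjugate addition of an arylboronic acid proceeds by transmetalation to the dicationic Pd–bis(oxazoline) complex, enantiodetermining migratory insertion of the bound enone that places the aryl group on C-3, and protonolysis of the Pd enolate, and the phenyl groups of the C2-symmetric ligand leave only one enone face open and so set the (S)-quaternary centre, the only stereocentre of each half.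

Step 5
Reactants: 8 (3S)-3-[2-(benzyloxy)-3-methoxy-5-methylphenyl]-3-methylcyclopentan-1-one
Product: 10 (4R)-4-[2-(benzyloxy)-3-methoxy-5-methylphenyl]-4-methylcyclopent-2-en-1-one, via lithium enolate 9 (not isolated)
Conditions: LDA (1.1 equiv), THF, −78 °C; PhS(=Nt-Bu)Cl (1.2 equiv), −78 °C
Reagents that add atoms: none
Why: In this Mukaiyama dehydrogenation LDA removes the unhindered C-5 proton rather than the neopentyl-type C-2 proton, the enolate is sulfinimidoylated at carbon and the adduct undergoes syn elimination, and because C-3 is quaternary the double bond can only form on the C-4/C-5 side (the descriptor changes by CIP ranking only).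

Step 6
Reactants: 10 (4R)-4-[2-(benzyloxy)-3-methoxy-5-methylphenyl]-4-methylcyclopent-2-en-1-one
Product: 12 (4R)-4-[2-(benzyloxy)-3-methoxy-5-methylphenyl]-4,5,5-trimethylcyclopent-2-en-1-one, via monomethyl enone 11 (not isolated)
Conditions: NaH (3 equiv), MeI (6 equiv), THF/DMF, 0 °C to rt
Reagents that add atoms: iodomethane, CI
Why: Exhaustive enolate alkylation is unambiguous here because C-5 is the only enolisable position of 10 (quaternary C-4 blocks γ-deprotonation), so both methyl groups must enter next to the stereocentre, which bears no hydrogen and cannot epimerise.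

Step 7
Reactants: 12 (4R)-4-[2-(benzyloxy)-3-methoxy-5-methylphenyl]-4,5,5-trimethylcyclopent-2-en-1-one
Product: 14 (3R)-3-(2-hydroxy-3-methoxy-5-methylphenyl)-2,2,3-trimethylcyclopentan-1-one, via saturated benzyl ether 13 (not isolated)
Conditions: H2 (1 atm), 10% Pd/C, EtOH, rt
Reagents that add atoms: none
Why: Heterogeneous catalytic hydrogenation saturates the disubstituted enone double bond and hydrogenolyses the aryl benzyl ether in the same operation, while the hindered ketone, the methyl ether and the quaternary centre are inert (14 may rest partly as its bridged hemiketal, which reopens in base).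

Step 8
Reactants: 14 (3R)-3-(2-hydroxy-3-methoxy-5-methylphenyl)-2,2,3-trimethylcyclopentan-1-one
Product: 16 2-methoxy-4-methyl-6-[(1S)-1,2,2-trimethylcyclopentyl]phenol, via hydrazone 15 (not isolated)
Conditions: N2H4·H2O, KOH, diethylene glycol, 130 °C, then 200 °C with removal of water
Reagents that add atoms: none
Why: Wolff–Kishner reduction in the Huang-Minlon form is the standard deoxygenation of 2,2,3,3-tetrasubstituted cyclopentanones of the cuparenone type, and the phenoxide formed in KOH keeps the ketone open and disfavours nucleophilic cleavage of the neighbouring methoxy group.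

Step 9
Reactants: 16 2-methoxy-4-methyl-6-[(1S)-1,2,2-trimethylcyclopentyl]phenol (two molecules)
Product: 20 4,4'-(ethane-1,2-diyl)bis{2-methoxy-6-[(1S)-1,2,2-trimethylcyclopentyl]phenol}, via phenoxyl radical 17 (not isolated), via p-quinone methide 18 (not isolated), via bis(phenoxyl) diradical 19 (not isolated)
Conditions: (t-BuO)2 (0.45 equiv per 16), PhCl (0.2 M), 130 °C, Ar, sealed tube
Reagents that add atoms: none
Why: tert-Butoxyl radicals from the peroxide abstract the phenolic hydrogen of 16 to give the persistent phenoxyl radical 17, which disproportionates to 16 and the p-quinone methide 18; two molecules of 18 join tail-to-tail at their exocyclic CH2 carbons to give the bis(phenoxyl) diradical 19, and 19 takes two hydrogen atoms from further 16, which restarts the cycle. The closest known reaction type is the oxidative benzylic dimerisation of 2,6-disubstituted 4-methylphenols, as in the conversion of 2,6-di-tert-butyl-4-methylphenol or 4-methylsyringol into the 1,2-bis(4-hydroxyaryl)ethane. No ring is closed and no stereocentre is formed: the driving force is rearomatisation of both cyclohexadienone rings, the two quaternary stereocentres are untouched, and an enantiopure monomer can give only the C2-symmetric (S,S)-dimer and no meso compound. Site selectivity against aryl–aryl and aryl–oxygen coupling is secured by the substrate, because the only free OH is the one para to the methyl group, its two ortho carbons carry the cyclopentyl quaternary carbon and the methoxy group, and oxygen-to-CH2 adducts of 18 revert thermally whereas the C–C bond does not. Chemoselectivity against further oxidation of 20 towards the stilbenequinone is handled by keeping the peroxide limiting, stopping short of full conversion and recycling 16.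

Step 10
Reactants: 20 4,4'-(ethane-1,2-diyl)bis{2-methoxy-6-[(1S)-1,2,2-trimethylcyclopentyl]phenol}
Product: 22 5,5'-(ethane-1,2-diyl)bis{3-[(1S)-1,2,2-trimethylcyclopentyl]benzene-1,2-diol}, via bis(bromobenzodioxaborole) 21 (not isolated)
Conditions: BBr3 (5 equiv), CH2Cl2, −78 to 0 °C; degassed H2O, Ar
Reagents that add atoms: none
Why: In this Lewis acid-mediated aryl methyl ether cleavage BBr3 binds the ether oxygen, bromide removes the methyl group by SN2 and the cyclic catechol borate is hydrolysed on work-up, conditions that leave the bibenzyl bridge and the quaternary centres untouched.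

Compound list
1 | creosol (2-methoxy-4-methylphenol) | Cc1ccc(O)c(OC)c1 | starting material
2 | 2-bromo-6-methoxy-4-methylphenol | Cc1cc(Br)c(O)c(OC)c1 | intermediate
3 | 2-(benzyloxy)-1-bromo-3-methoxy-5-methylbenzene | Cc1cc(Br)c(OCc2ccccc2)c(OC)c1 | intermediate
4 | [2-(benzyloxy)-3-methoxy-5-methylphenyl]lithium | [Li]c1cc(C)cc(OC)c1OCc1ccccc1 | intermediate
5 | lithium [2-(benzyloxy)-3-methoxy-5-methylphenyl]tri(propan-2-yloxy)borate | [Li+].CC(C)O[B-](OC(C)C)(OC(C)C)c1cc(C)cc(OC)c1OCc1ccccc1 | intermediate
6 | [2-(benzyloxy)-3-methoxy-5-methylphenyl]boronic acid | OB(O)c1cc(C)cc(OC)c1OCc1ccccc1 | intermediate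
7 | 3-methylcyclopent-2-en-1-one | CC1=CC(=O)CC1 | starting material
8 | (3S)-3-[2-(benzyloxy)-3-methoxy-5-methylphenyl]-3-methylcyclopentan-1-one | O=C1CC[C@](C)(c2cc(C)cc(OC)c2OCc2ccccc2)C1 | intermediate
9 | lithium (4S)-4-[2-(benzyloxy)-3-methoxy-5-methylphenyl]-4-methylcyclopent-1-en-1-olate | [Li]OC1=CC[C@](C)(c2cc(C)cc(OC)c2OCc2ccccc2)C1 | intermediate
10 | (4R)-4-[2-(benzyloxy)-3-methoxy-5-methylphenyl]-4-methylcyclopent-2-en-1-one | O=C1C=C[C@](C)(c2cc(C)cc(OC)c2OCc2ccccc2)C1 | intermediate
11 | (4S)-4-[2-(benzyloxy)-3-methoxy-5-methylphenyl]-4,5-dimethylcyclopent-2-en-1-one (both C-5 epimers) | O=C1C=C[C@](C)(c2cc(C)cc(OC)c2OCc2ccccc2)C1C | intermediate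
12 | (4R)-4-[2-(benzyloxy)-3-methoxy-5-methylphenyl]-4,5,5-trimethylcyclopent-2-en-1-one | O=C1C=C[C@](C)(c2cc(C)cc(OC)c2OCc2ccccc2)C1(C)C | intermediate
13 | (3R)-3-[2-(benzyloxy)-3-methoxy-5-methylphenyl]-2,2,3-trimethylcyclopentan-1-one | O=C1CC[C@](C)(c2cc(C)cc(OC)c2OCc2ccccc2)C1(C)C | intermediate
14 | (3R)-3-(2-hydroxy-3-methoxy-5-methylphenyl)-2,2,3-trimethylcyclopentan-1-one | O=C1CC[C@](C)(c2cc(C)cc(OC)c2O)C1(C)C | intermediate
15 | C-1 hydrazone of ketone 14 (quaternary centre unchanged) | NN=C1CC[C@](C)(c2cc(C)cc(OC)c2O)C1(C)C | intermediate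
16 | 2-methoxy-4-methyl-6-[(1S)-1,2,2-trimethylcyclopentyl]phenol | CC1(C)CCC[C@]1(C)c1cc(C)cc(OC)c1O | intermediate
17 | 2-methoxy-4-methyl-6-[(1S)-1,2,2-trimethylcyclopentyl]phenoxyl radical | CC1(C)CCC[C@]1(C)c1cc(C)cc(OC)c1[O] | intermediate
18 | 2-methoxy-4-methylidene-6-[(1S)-1,2,2-trimethylcyclopentyl]cyclohexa-2,5-dien-1-one | CC1(C)CCC[C@]1(C)C1=CC(=C)C=C(OC)C1=O | intermediate
19 | bis(phenoxyl) diradical of 20 (both phenolic hydrogens missing) | CC1(C)CCC[C@]1(C)c1cc(CCc2cc(OC)c([O])c([C@@]3(C)CCCC3(C)C)c2)cc(OC)c1[O] | intermediate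
20 | 4,4'-(ethane-1,2-diyl)bis{2-methoxy-6-[(1S)-1,2,2-trimethylcyclopentyl]phenol} | CC1(C)CCC[C@]1(C)c1cc(CCc2cc(OC)c(O)c([C@@]3(C)CCCC3(C)C)c2)cc(OC)c1O | intermediate
21 | 1,2-bis{2-bromo-7-[(1S)-1,2,2-trimethylcyclopentyl]-1,3,2-benzodioxaborol-5-yl}ethane | CC1(C)CCC[C@]1(C)c1cc(CCc3cc4OB(Br)Oc4c([C@@]5(C)CCCC5(C)C)c3)cc2OB(Br)Oc12 | intermediate
22 | 5,5'-(ethane-1,2-diyl)bis{3-[(1S)-1,2,2-trimethylcyclopentyl]benzene-1,2-diol} | CC1(C)CCC[C@]1(C)c1cc(CCc2cc(O)c(O)c([C@@]3(C)CCCC3(C)C)c2)cc(O)c1O | target

Total step count: 10. Longest linear sequence: 10 steps, from 1.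

Steps most likely to fail

1. Step 9. The first-formed bibenzyl may be oxidised further about as fast as the monomer. The phenoxyl radical may also be diverted into carbon–oxygen coupling or loss of the methoxy group, so that the material balance erodes. The fallback sets out from 16 and makes the same bond by reductive coupling of a benzylic halide.
   - Acetylation (Ac2O, DMAP, Et3N, CH2Cl2) should give 2-methoxy-4-methyl-6-[(1S)-1,2,2-trimethylcyclopentyl]phenyl acetate F1.
   - Wohl–Ziegler bromination (NBS, AIBN, PhCF3, reflux) should give 4-(bromomethyl)-2-methoxy-6-[(1S)-1,2,2-trimethylcyclopentyl]phenyl acetate F2.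
   - Titanocene(III)-catalysed Wurtz-type homocoupling (Cp2TiCl2 cat., Mn, THF, rt) should give the diacetate of 20 F3.
   - Methanolysis (K2CO3, MeOH) comes back to the route at 20.

2. Step 4. Protodeboronation of the electron-rich ortho-alkoxy boronic acid may outrun the slow insertion at the β,β-disubstituted enone, and the facial selectivity may erode with the bulky ortho substituent. The fallback sets out from 3 and skips the boronic acid.
   - Bromine–lithium exchange to 4 and transmetalation with Me2AlCl (THF, −78 °C to rt) should give [2-(benzyloxy)-3-methoxy-5-methylphenyl]dimethylalane F4.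
   - F4 is used in situ in a copper-catalysed asymmetric conjugate addition to 7 (Cu(OTf)2 and a chiral bidentate sulfonate-bearing N-heterocyclic carbene, THF, −30 °C).
   - Aqueous work-up comes back to the route at 8.

3. Step 8. Hydrazone formation at the carbonyl group flanked by the gem-dimethyl carbon may be sluggish, and the methyl ether may be lost during long heating in KOH. The fallback sets out from 12 and replaces the hydrazone chemistry by reductive desulfurisation.
   - Homogeneous hydrogenation of the alkene alone ((Ph3P)3RhCl, H2, benzene) allows 13 to be isolated.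
   - Thioketalisation (ethane-1,2-dithiol, BF3·OEt2, CH2Cl2) should give the 1,3-dithiolane of 13 F5.
   - Raney nickel (EtOH, reflux) should remove sulfur and the benzyl group together, which comes back to the route at 16.

Further compounds
F1 | step 9 | 2-methoxy-4-methyl-6-[(1S)-1,2,2-trimethylcyclopentyl]phenyl acetate | CC1(C)CCC[C@]1(C)c1cc(C)cc(OC)c1OC(C)=O
F2 | step 9 | 4-(bromomethyl)-2-methoxy-6-[(1S)-1,2,2-trimethylcyclopentyl]phenyl acetate | CC1(C)CCC[C@]1(C)c1cc(CBr)cc(OC)c1OC(C)=O
F3 | step 9 | diacetate of 20 | CC1(C)CCC[C@]1(C)c1cc(CCc2cc(OC)c(OC(C)=O)c([C@@]3(C)CCCC3(C)C)c2)cc(OC)c1OC(C)=O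
F4 | step 4 | [2-(benzyloxy)-3-methoxy-5-methylphenyl]dimethylalane | C[Al](C)c1cc(C)cc(OC)c1OCc1ccccc1
F5 | step 8 | 1,3-dithiolane of 13 | CC1(C)C2(SCCS2)CC[C@]1(C)c1cc(C)cc(OC)c1OCc1ccccc1
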